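**Plan**
1. Numbering (germacrane): C1(–O4)=C2H–C3H2–C4(CH3)(–O4)–C5H=C6(–O)–C7(=C11)–C8H(OR)–C9H2–C10(CH3)(OH)–C1; C12 is the lactone C=O, C13 the CH2OAc carbon, O4 the oxygen joining C4 and C1.
2. Cuts: both enol-ether C=C bonds go back to hemiketals (C1, C6), the γ-hydroxybutenolide to a furan (O, C6, C7, C11, C12), then the two ester C–O bonds, C1–C2 (ring opening, together with O4–C1), C8–C9, C2–C3 and C5–C6.
3. Enabling feature: C1 is a ketone carbon in disguise, α to the C10 carbinol and 1,4 to the C4 oxygen, so a C1 ketone made inside the ten-membered ring is caught by O4 as the oxolane (O4, C1, C2, C3, C4). The C5=C6–C7=C11 dienol lactone is an oxidised furan whose C6–C7 bond holds the C5 and C8 arms cis for ring closure.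
4. Forward: furan-3,4-diyldimethanol is alkylated at C6 with a C4–C5 epoxide unit, extended by a sulfonyl-activated C2, allylated at C8 (C9, C10, C14, C1 as a temporary γ-lactone) and hydrated at C10. The key step closes the ten-membered carbocycle (C1–C2) and the oxolane (O4–C1) in one operation; singlet oxygen then unmasks the butenolide, and a double dehydration makes C1=C2 and C5=C6.
5. Stereochemistry: C4 from (R)-2-methylglycidol (never attacked), C8 from the chiral iridium catalyst, C10 from C8 across the temporary lactone; the C5=C6 geometry and the bridge are dictated by the rings.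

Key step: step 10

Assumption: (R)-SEGPHOS is written in step 6 for the ligand antipode that gives the 8R carbinol; if the sense of induction is the reverse, the other antipode is used and nothing else changes.

Step 1
Reactants: 1 furan-3,4-diyldimethanol
Product: 2 [4-(TBS-oxymethyl)furan-3-yl]methanol (TBS = tert-butyldimethylsilyl)
Conditions: NaH (1.0 equiv), THF, 0 °C; TBSCl (1.0 equiv), 0 → 23 °C
Reagents that add atoms: tert-butyldimethylsilyl chloride, C[Si](C)(Cl)C(C)(C)C
Why: Monosilylation of a symmetrical diol through its monosodium alkoxide (O-silylation) should desymmetrise the furan; no stereocentre is formed.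

Step 2
Reactants: 3 (R)-2-methylglycidol
Product: 4 (S)-2-methylglycidyl tosylate
Conditions: TsCl, Et3N, DMAP (cat.), CH2Cl2, 0 °C
Reagents that add atoms: 4-toluenesulfonyl chloride, Cc1ccc(cc1)S(Cl)(=O)=O
Why: Tosylation of the primary hydroxyl leaves the quaternary epoxide carbon untouched, so the configuration of 3 is kept (the descriptor changes to S only through the priorities).

Step 3
Reactants: 2 [4-(TBS-oxymethyl)furan-3-yl]methanol; 4 (S)-2-methylglycidyl tosylate
Product: 7 [2-{[(S)-2-methyloxiran-2-yl]methyl}-4-(TBS-oxymethyl)furan-3-yl]methanol, via C6-lithiated lithium alkoxide 5 (not isolated), via tosyloxy alcohol 6 (not isolated)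
Conditions: n-BuLi (2.2 equiv), THF, −78 → 0 °C; 4, BF3·OEt2, −78 °C; then K2CO3, MeOH, 23 °C
Reagents that add atoms: none
Why: Alkoxide-directed ortho-lithiation puts lithium on the furan α-carbon next to the CH2OLi arm (C6), the furyllithium opens the BF3-activated epoxide at its CH2 carbon (SN2), and the tertiary alkoxide then displaces the tosylate (intramolecular Williamson closure, as with epichlorohydrin); C4 is never attacked and keeps the configuration from 3.

Step 4
Reactants: 7 [2-{[(S)-2-methyloxiran-2-yl]methyl}-4-(TBS-oxymethyl)furan-3-yl]methanol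
Product: 8 (S)-1-[3-(hydroxymethyl)-4-(TBS-oxymethyl)furan-2-yl]-2-methyl-4-(phenylsulfonyl)butan-2-ol
Conditions: PhSO2CH3 (4 equiv), n-BuLi (4 equiv), THF/DMPU, −78 → 0 °C
Reagents that add atoms: methyl phenyl sulfone, CS(=O)(=O)c1ccccc1
Why: The α-sulfonyl carbanion opens the 2,2-disubstituted epoxide at its CH2 carbon (SN2 epoxide opening), adding C2 with its activating group and freeing the tertiary C4 hydroxyl without touching the stereocentre.

Step 5
Reactants: 9 ethyl 2-(hydroxymethyl)acrylate
Product: 10 ethyl 2-{[(tert-butoxycarbonyl)oxy]methyl}acrylate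
Conditions: Boc2O, DMAP (5 mol %), CH2Cl2, 0 °C
Reagents that add atoms: di-tert-butyl dicarbonate, CC(C)(C)OC(=O)OC(=O)OC(C)(C)C
Why: DMAP-catalysed acylation of the allylic alcohol (carbonate formation) gives the allyl donor for step 6; no stereocentre.

Step 6
Reactants: 8 (S)-1-[3-(hydroxymethyl)-4-(TBS-oxymethyl)furan-2-yl]-2-methyl-4-(phenylsulfonyl)butan-2-ol; 10 ethyl 2-{[(tert-butoxycarbonyl)oxy]methyl}acrylate
Product: 12 (R)-3-methylidene-5-Ar-oxolan-2-one (Ar = 2-[(S)-2-hydroxy-2-methyl-4-(phenylsulfonyl)butyl]-4-(TBS-oxymethyl)furan-3-yl), via hydroxy acrylate 11 (not isolated)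
Conditions: [Ir(cod)Cl]2 (2.5 mol %), (R)-SEGPHOS (5 mol %), 4-chloro-3-nitrobenzoic acid (10 mol %), Cs2CO3 (20 mol %), THF, 60 °C
Reagents that add atoms: none
Why: Iridium-catalysed transfer-hydrogenative carbonyl allylation from the alcohol oxidation level (Krische 2-(alkoxycarbonyl)allylation): the primary alcohol is dehydrogenated to the aldehyde, the 2-(ethoxycarbonyl)allyl iridium species adds under control of the chiral cyclometallated catalyst to set C8 (R), and the alkoxide lactonises onto the ester.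

Step 7
Reactants: 12 (R)-3-methylidene-5-Ar-oxolan-2-one
Product: 14 (3S,5R)-3-hydroxy-3-methyl-5-Ar-oxolan-2-one (hydroxyl trans to Ar), via C10 hydroperoxide 13 (not isolated)
Conditions: Mn(dpm)3 (10 mol %), PhSiH3, O2 (1 atm), i-PrOH/CH2Cl2, 0 °C; then P(OEt)3
Reagents that add atoms: dioxygen, O=O
Why: Mukaiyama-type reductive hydration (hydrogen-atom transfer from a manganese hydride to the exocyclic CH2, capture of the tertiary α-acyl radical by O2, phosphite reduction of the hydroperoxide); O2 is expected to approach the planar C10 radical anti to the furyl group on C8 across the five-membered lactone, placing the hydroxyl trans to it (10S).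

Step 8
Reactants: 14 (3S,5R)-3-hydroxy-3-methyl-5-Ar-oxolan-2-one
Product: 15 (2S,4R)-2,4-dihydroxy-N-methoxy-N,2-dimethyl-4-Ar-butanamide
Conditions: MeNH(OMe)·HCl, AlMe3, CH2Cl2, 0 → 23 °C
Reagents that add atoms: N,O-dimethylhydroxylamine hydrochloride, CNOC.Cl
Why: Aminolysis of the γ-lactone by the aluminium amide (Weinreb amide formation) unties C1 from O8 and makes C1 an acyl donor that accepts a carbanion only once; no stereocentre is touched.

Step 9
Reactants: 15 (2S,4R)-2,4-dihydroxy-N-methoxy-N,2-dimethyl-4-Ar-butanamide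
Product: 16 (2S,4R)-2-hydroxy-N-methoxy-N,2-dimethyl-4-(TBS-oxy)-4-Ar-butanamide
Conditions: TBSOTf (1.1 equiv), 2,6-lutidine, CH2Cl2, −78 °C
Reagents that add atoms: tert-butyldimethylsilyl triflate, C[Si](C)(OS(=O)(=O)C(F)(F)F)C(C)(C)C
Why: Low-temperature silylation with a limiting amount of silyl triflate should take the secondary C8 hydroxyl in preference to the two tertiary ones (silyl ether protection), which blocks relactonisation and keeps O8 away from C1 in step 10.

Step 10
Reactants: 16 (2S,4R)-2-hydroxy-N-methoxy-N,2-dimethyl-4-(TBS-oxy)-4-Ar-butanamide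
Product: 20 furan-fused 1,4-epoxy hemiketal (ten-membered carbocycle C1–C10 fused to the furan at C6–C7, O4 bridging C4 and C1, 1-OH, 2-phenylsulfonyl as both epimers, 8-O-TBS, 10-OH, 13-O-TBS), via sulfonyl carbanion 17 (not isolated), via lithium aminal 18 (not isolated), via keto alcohol 19 (not isolated)
Conditions: LiN(i-Pr)2 (3.5 equiv), THF, −78 °C, slow addition of 16 (final 0.003 M), −78 → −20 °C; aq. NH4Cl, 23 °C
Reagents that add atoms: none
Why: Proposed new method: LiN(i-Pr)2 removes the two hydroxyl protons and the C2–H next to the sulfone, and the sulfonyl carbanion adds to the only electrophile in the molecule, the N-methoxy-N-methylamide carbon C1, in a 10-exo-trig closure whose chelated lithium aminal 18 can neither collapse nor revert before work-up, so each ring takes up exactly one carbanion and the closure is irreversible; the closest known reactions are the acylation of α-sulfonyl carbanions by Weinreb amides between two molecules and sulfonyl-carbanion macrocyclisations by alkylation, whereas a medium ring closed by this acylation has no precedent. On quenching, 18 releases keto alcohol 19, whose C4 hydroxyl lies 1,4 to the C1 carbonyl across the ring and should add at once in a transannular 5-exo-trig closure to give the oxolane bridge. The hemiketal centre C1 is fixed by C4, because the six-atom tether C5–C10 can span the oxolane only cis; the sulfonyl-bearing C2 forms as a mixture that is erased in step 11. Ring closure must beat oligomerisation, which is secured by the furan (its C6–C7 bond holds the C5 and C8 arms cis like a cis-alkene), by the two quaternary carbinol carbons C4 and C10 and by high dilution; the ketone must be taken by O4 alone, which the silyl ether on O8 secures.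

Step 11
Reactants: 20 furan-fused 1,4-epoxy hemiketal (2-phenylsulfonyl)
Product: 21 desulfonylated hemiketal (1,4-epoxy, 1-OH, 8-O-TBS, 10-OH, 13-O-TBS)
Conditions: aluminium amalgam Al(Hg), THF/H2O (9:1), 0 → 23 °C
Reagents that add atoms: none
Why: Reductive C–S cleavage of the β-keto sulfone that is in equilibrium with the hemiketal (aluminium amalgam desulfonylation) removes the activating group, and the ketone re-closes onto O4.

Step 12
Reactants: 21 desulfonylated hemiketal
Product: 22 8,13-diol (1,4-epoxy, 1-OH, 8-OH, 10-OH, 13-OH)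
Conditions: Bu4NF, AcOH (1:1), THF, 0 → 23 °C
Reagents that add atoms: none
Why: Fluoride cleavage of both silyl ethers, buffered with acetic acid so that the hemiketal is not opened to an α-ketol under basic conditions.

Step 13
Reactants: 22 8,13-diol
Product: 23 13-acetate (1,4-epoxy, 1-OH, 8-OH, 10-OH, 13-OAc)
Conditions: Ac2O (1.1 equiv), 2,4,6-collidine, CH2Cl2, −20 °C
Reagents that add atoms: acetic anhydride, CC(=O)OC(C)=O
Why: Acylation of the unhindered primary furylmethyl hydroxyl should be much faster than that of the flanked secondary C8 hydroxyl or the tertiary ones (selective acetylation with a weak base at low temperature).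

Step 14
Reactants: 23 13-acetate
Product: 24 13-acetate 8-methacrylate (1,4-epoxy, 1-OH, 10-OH)
Conditions: methacrylic anhydride, Et3N, DMAP (cat.), CH2Cl2, 0 → 23 °C
Reagents that add atoms: methacrylic anhydride, C=C(C)C(=O)OC(=O)C(C)=C
Why: DMAP-catalysed acyl transfer (Steglich-type) to the only remaining non-tertiary hydroxyl gives the C8 ester; the tertiary C10 and hemiketal hydroxyls should not react under these conditions.

Step 15
Reactants: 24 13-acetate 8-methacrylate
Product: 26 γ-hydroxybutenolide (6-hydroxy-6,12-olide, 7(11)-ene, C6 epimers; 1,4-epoxy, 1-OH, 10-OH), via furan endoperoxide 25 (not isolated)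
Conditions: O2, visible light, tetraphenylporphyrin (cat.), i-Pr2NEt, CH2Cl2, −78 °C
Reagents that add atoms: dioxygen, O=O
Why: [4+2] cycloaddition of singlet oxygen across C6 and C12 of the electron-rich furan, then base-induced Kornblum–DeLaMare fragmentation of the endoperoxide, whose only bridgehead hydrogen is on C12, so C12 becomes the lactone carbonyl and C6 the hemiketal carbon; the methacrylate is too electron-poor to react.

Step 16
Reactants: 26 γ-hydroxybutenolide
Product: 28 CNP0394509.1 (target), via 1-hydroxy dienolide 27 (not isolated)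
Conditions: pyridinium p-toluenesulfonate (0.2 equiv), 4 Å molecular sieves, toluene, 70 °C
Reagents that add atoms: none
Why: Acid-catalysed E1 dehydration of both hemiketals through their oxocarbenium ions: C6 can lose a proton only from C5 and C1 only from C2 (C7 and C10 carry none), the ten-membered ring holds C4 and C7 cis across the new C5=C6 bond, the oxolane fixes C1=C2, and the sieves remove the water.

**Compound list**
1 | furan-3,4-diyldimethanol | OCc1cocc1CO | starting material
2 | [4-(TBS-oxymethyl)furan-3-yl]methanol | OCc1cocc1CO[Si](C)(C)C(C)(C)C | intermediate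
3 | (R)-2-methylglycidol, (R)-(2-methyloxiran-2-yl)methanol | OC[C@]1(C)CO1 | starting material
4 | (S)-2-methylglycidyl tosylate (same spatial arrangement as 3) | Cc1ccc(cc1)S(=O)(=O)OC[C@]1(C)CO1 | intermediate
5 | lithium [2-lithio-4-(TBS-oxymethyl)furan-3-yl]methoxide (formed in the flask) | [Li]OCc1c(CO[Si](C)(C)C(C)(C)C)coc1[Li] | intermediate
6 | (S)-2-hydroxy-3-[3-(hydroxymethyl)-4-(TBS-oxymethyl)furan-2-yl]-2-methylpropyl tosylate (formed in the flask) | OCc1c(CO[Si](C)(C)C(C)(C)C)coc1C[C@](C)(O)COS(=O)(=O)c2ccc(C)cc2 | intermediate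
7 | [2-{[(S)-2-methyloxiran-2-yl]methyl}-4-(TBS-oxymethyl)furan-3-yl]methanol | OCc1c(CO[Si](C)(C)C(C)(C)C)coc1C[C@@]2(C)CO2 | intermediate
8 | (S)-1-[3-(hydroxymethyl)-4-(TBS-oxymethyl)furan-2-yl]-2-methyl-4-(phenylsulfonyl)butan-2-ol | OCc1c(CO[Si](C)(C)C(C)(C)C)coc1C[C@](C)(O)CCS(=O)(=O)c2ccccc2 | intermediate
9 | ethyl 2-(hydroxymethyl)acrylate | C=C(CO)C(=O)OCC | starting material
10 | ethyl 2-{[(tert-butoxycarbonyl)oxy]methyl}acrylate | C=C(COC(=O)OC(C)(C)C)C(=O)OCC | intermediate
11 | ethyl (R)-4-hydroxy-2-methylidene-4-Ar-butanoate (formed in the flask) | C=C(C[C@@H](O)c1c(CO[Si](C)(C)C(C)(C)C)coc1C[C@](C)(O)CCS(=O)(=O)c2ccccc2)C(=O)OCC | intermediate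
12 | (R)-3-methylidene-5-Ar-oxolan-2-one | C=C1C[C@@H](OC1=O)c2c(CO[Si](C)(C)C(C)(C)C)coc2C[C@](C)(O)CCS(=O)(=O)c3ccccc3 | intermediate
13 | (3S,5R)-3-hydroperoxy-3-methyl-5-Ar-oxolan-2-one (formed in the flask) | C[C@]1(OO)C[C@@H](OC1=O)c2c(CO[Si](C)(C)C(C)(C)C)coc2C[C@](C)(O)CCS(=O)(=O)c3ccccc3 | intermediate
14 | (3S,5R)-3-hydroxy-3-methyl-5-Ar-oxolan-2-one | C[C@]1(O)C[C@@H](OC1=O)c2c(CO[Si](C)(C)C(C)(C)C)coc2C[C@](C)(O)CCS(=O)(=O)c3ccccc3 | intermediate
15 | (2S,4R)-2,4-dihydroxy-N-methoxy-N,2-dimethyl-4-Ar-butanamide | CON(C)C(=O)[C@@](C)(O)C[C@@H](O)c1c(CO[Si](C)(C)C(C)(C)C)coc1C[C@](C)(O)CCS(=O)(=O)c2ccccc2 | intermediate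
16 | (2S,4R)-2-hydroxy-N-methoxy-N,2-dimethyl-4-(TBS-oxy)-4-Ar-butanamide | CON(C)C(=O)[C@@](C)(O)C[C@@H](O[Si](C)(C)C(C)(C)C)c1c(CO[Si](C)(C)C(C)(C)C)coc1C[C@](C)(O)CCS(=O)(=O)c2ccccc2 | intermediate
17 | trilithium salt of 16, lithiated at O10, O4 and C2 (formed in the flask) | CON(C)C(=O)[C@@](C)(O[Li])C[C@@H](O[Si](C)(C)C(C)(C)C)c1c(CO[Si](C)(C)C(C)(C)C)coc1C[C@](C)(O[Li])CC([Li])S(=O)(=O)c2ccccc2 | intermediate
18 | macrocyclic lithium aminal at C1 (ten-membered ring closed, trilithium salt; formed in the flask) | CON(C)C1(O[Li])C(S(=O)(=O)c2ccccc2)C[C@@](C)(O[Li])Cc3occ(CO[Si](C)(C)C(C)(C)C)c3[C@H](O[Si](C)(C)C(C)(C)C)C[C@]1(C)O[Li] | intermediate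
19 | furan-fused ten-membered keto alcohol (C1 ketone, 2-phenylsulfonyl, 4-OH, 8-O-TBS, 10-OH, 13-O-TBS; formed in the flask) | O=C1C(S(=O)(=O)c2ccccc2)C[C@@](C)(O)Cc3occ(CO[Si](C)(C)C(C)(C)C)c3[C@H](O[Si](C)(C)C(C)(C)C)C[C@]1(C)O | intermediate
20 | furan-fused 1,4-epoxy hemiketal (1-OH on the face of the C4 methyl, 2-phenylsulfonyl epimers, 8-O-TBS, 10-OH, 13-O-TBS) | C[C@]1(O)C[C@@H](O[Si](C)(C)C(C)(C)C)c2c(CO[Si](C)(C)C(C)(C)C)coc2C[C@@]3(C)CC(S(=O)(=O)c4ccccc4)[C@]1(O)O3 | intermediate
21 | desulfonylated 1,4-epoxy hemiketal (8-O-TBS, 13-O-TBS) | C[C@]1(O)C[C@@H](O[Si](C)(C)C(C)(C)C)c2c(CO[Si](C)(C)C(C)(C)C)coc2C[C@@]3(C)CC[C@]1(O)O3 | intermediate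
22 | 1,4-epoxy hemiketal 8,13-diol | C[C@]1(O)C[C@@H](O)c2c(CO)coc2C[C@@]3(C)CC[C@]1(O)O3 | intermediate
23 | 1,4-epoxy hemiketal 13-acetate | C[C@]1(O)C[C@@H](O)c2c(COC(C)=O)coc2C[C@@]3(C)CC[C@]1(O)O3 | intermediate
24 | 1,4-epoxy hemiketal 13-acetate 8-methacrylate | C[C@]1(O)C[C@@H](OC(=O)C(C)=C)c2c(COC(C)=O)coc2C[C@@]3(C)CC[C@]1(O)O3 | intermediate
25 | 6,12-endoperoxide of 24 (formed in the flask) | C[C@]1(O)C[C@@H](OC(=O)C(C)=C)C2=C(COC(C)=O)C3OOC2(O3)C[C@@]4(C)CC[C@]1(O)O4 | intermediate
26 | γ-hydroxybutenolide (6-hydroxy-6,12-olide, 7(11)-ene, C6 epimers; 1,4-epoxy, 1-OH) | C[C@]1(O)C[C@@H](OC(=O)C(C)=C)C2=C(COC(C)=O)C(=O)OC2(O)C[C@@]3(C)CC[C@]1(O)O3 | intermediate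
27 | 1-hydroxy-1,4-epoxy 5E,7(11)-dien-6,12-olide (formed in the flask) | C=C(C)C(=O)O[C@@H]1C[C@](C)(O)[C@]2(O)CC[C@](C)(/C=C3/OC(=O)C(COC(C)=O)=C31)O2 | intermediate
28 | CNP0394509.1 | C=C(C)C(=O)O[C@@H]1C[C@](C)(O)C2=CC[C@](C)(/C=C3/OC(=O)C(COC(C)=O)=C31)O2 | target

**Step count**
Total: 16 steps. Longest linear sequence: 14 steps (steps 1, 3, 4, 6–16, from 1 to 28).

**Steps most likely to fail**

Step 10 (ring closure): intermolecular acylation (oligomerisation) may win over ring closure, or the hindered amide may not accept the carbanion. The fallback sets out from 16. i-Bu2AlH (THF, −78 °C) reduces the amide to the α-hydroxy aldehyde F1. LiN(i-Pr)2 (3.3 equiv, THF, −78 °C, high dilution) then adds the sulfonyl carbanion to this unhindered aldehyde, the addition stage of a Julia–Lythgoe olefination run within one molecule, giving the macrocyclic β-hydroxy sulfone F2. Dess–Martin periodinane oxidises the secondary C1 carbinol to keto alcohol 19, which closes to 20, where the route is rejoined.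

Step 16 (double dehydration): elimination at the bridgehead hemiketal may stall, or be diverted to internal ketal formation between C1 and C6 or to an acyloin-type shift at the neighbouring tertiary carbinol. The fallback sets out from 26. (CF3CO)2O and pyridine (CH2Cl2, −20 → 0 °C) acylate the three hydroxyls to the tris(trifluoroacetate) F3. Its two hemiketal esters ionise and lose the C5 and C2 protons to pyridine, leaving the 10-O-trifluoroacetate of 28 F4. NaHCO3 in MeOH (0 °C) cleaves this tertiary trifluoroacetate without touching acetate or methacrylate and gives 28.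

Step 7 (C10 hydration): facial selectivity in the oxygen capture at C10 may be poor. The fallback sets out from 12. NaBH4 (MeOH, 0 °C) reduces the exocyclic double bond by conjugate addition to the α-methyl lactone F5 (both C10 epimers). KN(SiMe3)2 (2.2 equiv, THF, −78 °C) forms the lactone enolate, and 2-(phenylsulfonyl)-3-phenyloxaziridine hydroxylates it from the face away from the C8 furyl group (Davis oxidation) to give 14.

Further compounds
F1 | step 10 | (2S,4R)-2-hydroxy-2-methyl-4-(TBS-oxy)-4-Ar-butanal | O=C[C@@](C)(O)C[C@@H](O[Si](C)(C)C(C)(C)C)c1c(CO[Si](C)(C)C(C)(C)C)coc1C[C@](C)(O)CCS(=O)(=O)c2ccccc2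
F2 | step 10 | furan-fused ten-membered β-hydroxy sulfone (1-OH and 2-phenylsulfonyl as mixtures, 4-OH, 8-O-TBS, 10-OH, 13-O-TBS) | OC1C(S(=O)(=O)c2ccccc2)C[C@@](C)(O)Cc3occ(CO[Si](C)(C)C(C)(C)C)c3[C@H](O[Si](C)(C)C(C)(C)C)C[C@]1(C)O
F3 | step 16 | 1,6,10-tris(trifluoroacetate) of 26 | C[C@]1(OC(=O)C(F)(F)F)C[C@@H](OC(=O)C(C)=C)C2=C(COC(C)=O)C(=O)OC2(OC(=O)C(F)(F)F)C[C@@]3(C)CC[C@]1(OC(=O)C(F)(F)F)O3
F4 | step 16 | 10-O-trifluoroacetate of 28 | C=C(C)C(=O)O[C@@H]1C[C@](C)(OC(=O)C(F)(F)F)C2=CC[C@](C)(/C=C3/OC(=O)C(COC(C)=O)=C31)O2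
F5 | step 7 | (5R)-3-methyl-5-Ar-oxolan-2-one (C3 epimers) | CC1C[C@@H](OC1=O)c2c(CO[Si](C)(C)C(C)(C)C)coc2C[C@](C)(O)CCS(=O)(=O)c3ccccc3
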